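**Plan**

- Retrosynthesis: after removal of six benzyl ethers, ring C of the flavanone half is cut at two bonds to ring A, the acyl–aryl bond C4–C4a and the aryl ether bond O1–C8a. Ring A becomes 3,5-bis(benzyloxy)benzyne, and O1–C2–C3–C4 becomes a β-silyloxy N-methoxy-N-methylamide.
- Enabling feature: O1 and the C4 acyl carbon sit on adjacent carbons (C8a, C4a) of phloroglucinol ring A, and the C5 oxygen flanks C4a. This is the pattern expected when an O-nucleophile adds to a 3-alkoxybenzyne (oxygen meta, carbanion ortho to the alkoxy group), and the carbanion then lies six atoms from the amide carbonyl.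
- The amide is cut at C2–C3 by an auxiliary-controlled anti-aldol between an arylacetyl oxazolidinone and 4-(benzyloxy)benzaldehyde. The arylacetic acid already carries the benzyl-protected flavone half (chalcone, then flavone, then palladium-catalysed acetate arylation at a bromide).
- Forward order: flavone rings, then the C2–C3 bond with both stereocentres, then ring C of the flavanone by aryne annulation, then global debenzylation.
- Stereochemistry: C2 (R) and C3 (S) come from the anti-aldol. The C2–O bond is never broken afterwards, and 2,3-trans is also the thermodynamic arrangement.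

Key step: step 11

Remark: the SMILES is read as (2R,3S), that is 2,3-trans; the acetophenone, the bromoaldehyde, the zinc reagent, the oxazolidinone, 4-(benzyloxy)benzaldehyde and 3,5-bis(benzyloxy)phenol are taken as purchasable.
Abbreviations in names: Bn = benzyl; Chr = 5,7-bis(benzyloxy)-4-oxo-4H-chromen-2-yl; ArF = 2-(benzyloxy)-5-(Chr)phenyl.

**Route**

Step 1
Reactants: 1 1-[2,4-bis(benzyloxy)-6-hydroxyphenyl]ethan-1-one; 2 4-(benzyloxy)-3-bromobenzaldehyde
Product: 3 (E)-1-[2,4-bis(benzyloxy)-6-hydroxyphenyl]-3-[4-(benzyloxy)-3-bromophenyl]prop-2-en-1-one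
Conditions: KOH, EtOH/THF, rt
Reagents that add atoms: none
Why: Claisen–Schmidt condensation of the methyl ketone with a non-enolisable aldehyde should give the (E)-chalcone, the free 2'-hydroxyl being carried as its phenoxide.

Step 2
Reactants: 3 the chalcone
Product: 4 5,7-bis(benzyloxy)-2-[4-(benzyloxy)-3-bromophenyl]-4H-chromen-4-one
Conditions: I2 (cat.), DMSO, 130 °C
Reagents that add atoms: none
Why: Iodine-catalysed oxidative cyclisation of a 2'-hydroxychalcone in DMSO (oxa-Michael closure, α-iodination, loss of HI, reoxidation by DMSO) is the standard flavone synthesis and should leave the aryl bromide and benzyl ethers untouched.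

Step 3
Reactants: 4 the bromoflavone; 5 (2-tert-butoxy-2-oxoethyl)zinc bromide
Product: 6 tert-butyl 2-(ArF)acetate
Conditions: Pd2(dba)3 (cat.), XPhos, THF, 65 °C
Reagents that add atoms: none
Why: Palladium-catalysed α-arylation of an ester through its Reformatsky zinc enolate (Negishi-type coupling at zerovalent palladium) runs without added base, so the chromone should survive, and ortho-alkoxy aryl bromides are competent partners.

Step 4
Reactants: 6 the tert-butyl ester
Product: 7 2-(ArF)acetic acid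
Conditions: TFA, CH2Cl2, 0 °C to rt
Reagents that add atoms: none
Why: Acidolysis of the tert-butyl ester with loss of isobutene should free the acid, benzyl ethers and chromone being stable to brief TFA treatment.

Step 5
Reactants: 7 the arylacetic acid; 8 (R)-4-benzyl-1,3-oxazolidin-2-one
Product: 10 (R)-4-benzyl-3-[2-(ArF)acetyl]-1,3-oxazolidin-2-one, via mixed pivalic anhydride 9 (not isolated)
Conditions: PivCl, Et3N, THF, −20 °C; then 8, LiCl, rt
Reagents that add atoms: none
Why: N-acylation of the oxazolidinone through the mixed pivalic anhydride under LiCl/Et3N is the standard mild imide synthesis and avoids ketene formation from the arylacetic acid.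

Step 6
Reactants: 10 the N-acyl oxazolidinone; 11 4-(benzyloxy)benzaldehyde
Product: 13 (R)-4-benzyl-3-[(2S,3R)-2-(ArF)-3-[4-(benzyloxy)phenyl]-3-hydroxypropanoyl]-1,3-oxazolidin-2-one (anti-aldol adduct), via trimethylsilyl ether 12 (not isolated)
Conditions: MgCl2 (cat.), Et3N, TMSCl, EtOAc, rt; then TFA, MeOH
Reagents that add atoms: none
Why: Magnesium halide-catalysed anti-aldol of an N-acyloxazolidinone: the chelated Z-enolate from soft enolisation should add to the aromatic aldehyde on the face away from the benzyl group of the (R)-auxiliary, setting C3 (S) and C2 (R) of the target, while silylation of the aldolate turns the catalyst over and blocks retro-aldol.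

Step 7
Reactants: 13 the anti-aldol adduct
Product: 14 (2S,3R)-2-(ArF)-3-[4-(benzyloxy)phenyl]-3-hydroxy-N-methoxy-N-methylpropanamide
Conditions: MeNHOMe·HCl, AlMe3, CH2Cl2, −10 to 0 °C; Rochelle salt work-up
Reagents that add atoms: N,O-dimethylhydroxylamine hydrochloride (CNOC.Cl)
Why: Aluminium amide transamination of a β-hydroxy imide, assisted by the free hydroxyl, should give the Weinreb amide without touching either stereocentre and release the auxiliary.

Step 8
Reactants: 14 the β-hydroxy Weinreb amide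
Product: 15 (2S,3R)-2-(ArF)-3-[4-(benzyloxy)phenyl]-N-methoxy-N-methyl-3-(triethylsilyloxy)propanamide
Conditions: TESCl, imidazole, DMF, 0 °C to rt
Reagents that add atoms: chlorotriethylsilane (CC[Si](Cl)(CC)CC)
Why: Standard silylation of the secondary benzylic alcohol gives an ether that is stable to chromatography yet cleaved by fluoride, so it serves as a latent alkoxide for step 11.

Step 9
Reactants: 16 3,5-bis(benzyloxy)phenol
Product: 17 3,5-bis(benzyloxy)-2-bromophenol
Conditions: NBS, CH2Cl2, −78 °C to rt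
Reagents that add atoms: N-bromosuccinimide (O=C1CCC(=O)N1Br)
Why: Electrophilic bromination of the electron-rich phenol at low temperature should go ortho to the hydroxyl, the position between the two benzyloxy groups being more hindered.

Step 10
Reactants: 17 the bromophenol
Product: 20 3,5-bis(benzyloxy)-2-(trimethylsilyl)phenyl trifluoromethanesulfonate, via aryl trimethylsilyl ether 18 (not isolated), via lithium 2-silylphenolate 19 (not isolated)
Conditions: HMDS, THF, 70 °C; then n-BuLi, THF, −100 °C; then Tf2O, −100 °C to rt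
Reagents that add atoms: hexamethyldisilazane (C[Si](C)(C)N[Si](C)(C)C); trifluoromethanesulfonic anhydride (O=S(=O)(OS(=O)(=O)C(F)(F)F)C(F)(F)F)
Why: O-silylation, bromine–lithium exchange and 1,3 O-to-C silyl shift (retro-Brook rearrangement) should give the 2-silylphenoxide, which is triflated in the same flask to the 2-silylaryl triflate aryne precursor.

Step 11
Reactants: 15 the β-triethylsilyloxy Weinreb amide; 20 the 2-silylaryl triflate
Product: 25 (2R,3S)-3-(ArF)-5,7-bis(benzyloxy)-2-[4-(benzyloxy)phenyl]chroman-4-one, via potassium alkoxide 21 (not isolated), via aryne 22 (not isolated), via aryl potassium 23 (not isolated), via hemiaminal alkoxide 24 (not isolated)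
Conditions: KF, 18-crown-6, THF, −20 to 0 °C, 20 added slowly; then aq NH4Cl
Reagents that add atoms: none
Why: Proposed new method: fluoride strips the triethylsilyl group from 15 and triggers 1,2-elimination of 20, so that potassium alkoxide 21 and 3,5-bis(benzyloxy)benzyne 22 are released side by side with no proton donor present; O-attack on 22 gives aryl potassium 23, whose carbanion adds to the Weinreb amide carbonyl to give hemiaminal alkoxide 24, which collapses to ketone 25 only on aqueous work-up. The closest known reaction type is the fluoride-induced annulation of arynes with salicylate esters (xanthones) or amino esters (acridones, indolinones), that is heteroatom arylation followed by acyl capture of the aryl anion; an aliphatic β-silyloxy amide as donor is the untested part. The dihydropyranone ring C closes 6-exo-trig by the bond from the former silyl-bearing aryne carbon (C4a) to the amide carbon (C4), the O1–C8a bond having formed in the preceding elementary step. No stereocentre is created: C2 keeps its configuration because its C–O bond is never broken, and C3, set in step 6, is also the thermodynamically preferred 2,3-trans (diequatorial) arrangement. The step needs regioselective addition to the aryne, secured by the 3-benzyloxy group, which polarises the triple bond so that oxygen adds at the remote carbon and the carbanion develops next to OBn, the C8a/C4a/C5 pattern of ring A. It also needs the carbanion to acylate faster than it is quenched and the alkoxide to be arylated faster than it undergoes retro-aldol cleavage, which the proton-free unmasking, the low temperature, the weakly acidifying amide and the base-stable adduct 24 are meant to secure.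

Step 12
Reactants: 25 the hexabenzyl ether
Product: 26 (2R,3S)-5,7-dihydroxy-3-[2-hydroxy-5-(5,7-dihydroxy-4-oxo-4H-chromen-2-yl)phenyl]-2-(4-hydroxyphenyl)chroman-4-one
Conditions: H2 (1 atm), Pd/C, EtOAc/MeOH, rt
Reagents that add atoms: none
Why: Catalytic hydrogenolysis should cleave all six benzyl ethers under neutral conditions that do not epimerise C2 or C3, the flavone C2=C3 bond and the hydrogen-bonded aryl ketones being expected to survive at atmospheric pressure.

**Compound list**

1 | 1-[2,4-bis(benzyloxy)-6-hydroxyphenyl]ethan-1-one | CC(=O)c1c(O)cc(OCc2ccccc2)cc1OCc1ccccc1 | starting material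
2 | 4-(benzyloxy)-3-bromobenzaldehyde | O=Cc1ccc(OCc2ccccc2)c(Br)c1 | starting material
3 | (E)-1-[2,4-bis(benzyloxy)-6-hydroxyphenyl]-3-[4-(benzyloxy)-3-bromophenyl]prop-2-en-1-one | O=C(/C=C/c1ccc(OCc2ccccc2)c(Br)c1)c1c(O)cc(OCc2ccccc2)cc1OCc1ccccc1 | intermediate
4 | 5,7-bis(benzyloxy)-2-[4-(benzyloxy)-3-bromophenyl]-4H-chromen-4-one | O=c1cc(-c2ccc(OCc3ccccc3)c(Br)c2)oc2cc(OCc3ccccc3)cc(OCc3ccccc3)c12 | intermediate
5 | (2-tert-butoxy-2-oxoethyl)zinc bromide | CC(C)(C)OC(=O)C[Zn]Br | starting material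
6 | tert-butyl 2-{2-(benzyloxy)-5-[5,7-bis(benzyloxy)-4-oxo-4H-chromen-2-yl]phenyl}acetate | CC(C)(C)OC(=O)Cc1cc(-c2cc(=O)c3c(OCc4ccccc4)cc(OCc4ccccc4)cc3o2)ccc1OCc1ccccc1 | intermediate
7 | 2-{2-(benzyloxy)-5-[5,7-bis(benzyloxy)-4-oxo-4H-chromen-2-yl]phenyl}acetic acid | OC(=O)Cc1cc(-c2cc(=O)c3c(OCc4ccccc4)cc(OCc4ccccc4)cc3o2)ccc1OCc1ccccc1 | intermediate
8 | (R)-4-benzyl-1,3-oxazolidin-2-one | O=C1N[C@H](Cc2ccccc2)CO1 | starting material
9 | mixed anhydride of acid 7 with pivalic acid | CC(C)(C)C(=O)OC(=O)Cc1cc(-c2cc(=O)c3c(OCc4ccccc4)cc(OCc4ccccc4)cc3o2)ccc1OCc1ccccc1 | intermediate (not isolated)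
10 | (R)-4-benzyl-3-(2-{2-(benzyloxy)-5-[5,7-bis(benzyloxy)-4-oxo-4H-chromen-2-yl]phenyl}acetyl)-1,3-oxazolidin-2-one | O=C(Cc1cc(-c2cc(=O)c3c(OCc4ccccc4)cc(OCc4ccccc4)cc3o2)ccc1OCc1ccccc1)N1[C@H](Cc2ccccc2)COC1=O | intermediate
11 | 4-(benzyloxy)benzaldehyde | O=Cc1ccc(OCc2ccccc2)cc1 | starting material
12 | O-trimethylsilyl ether of anti-aldol adduct 13, (2S,3R) | O=C([C@@H](c1cc(-c2cc(=O)c3c(OCc4ccccc4)cc(OCc4ccccc4)cc3o2)ccc1OCc1ccccc1)[C@@H](O[Si](C)(C)C)c1ccc(OCc2ccccc2)cc1)N1[C@H](Cc2ccccc2)COC1=O | intermediate (not isolated)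
13 | (R)-4-benzyl-3-[(2S,3R)-2-{2-(benzyloxy)-5-[5,7-bis(benzyloxy)-4-oxo-4H-chromen-2-yl]phenyl}-3-[4-(benzyloxy)phenyl]-3-hydroxypropanoyl]-1,3-oxazolidin-2-one | O=C([C@@H](c1cc(-c2cc(=O)c3c(OCc4ccccc4)cc(OCc4ccccc4)cc3o2)ccc1OCc1ccccc1)[C@@H](O)c1ccc(OCc2ccccc2)cc1)N1[C@H](Cc2ccccc2)COC1=O | intermediate
14 | (2S,3R)-2-{2-(benzyloxy)-5-[5,7-bis(benzyloxy)-4-oxo-4H-chromen-2-yl]phenyl}-3-[4-(benzyloxy)phenyl]-3-hydroxy-N-methoxy-N-methylpropanamide | CON(C)C(=O)[C@@H](c1cc(-c2cc(=O)c3c(OCc4ccccc4)cc(OCc4ccccc4)cc3o2)ccc1OCc1ccccc1)[C@@H](O)c1ccc(OCc2ccccc2)cc1 | intermediate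
15 | (2S,3R)-2-{2-(benzyloxy)-5-[5,7-bis(benzyloxy)-4-oxo-4H-chromen-2-yl]phenyl}-3-[4-(benzyloxy)phenyl]-N-methoxy-N-methyl-3-(triethylsilyloxy)propanamide | CON(C)C(=O)[C@@H](c1cc(-c2cc(=O)c3c(OCc4ccccc4)cc(OCc4ccccc4)cc3o2)ccc1OCc1ccccc1)[C@@H](O[Si](CC)(CC)CC)c1ccc(OCc2ccccc2)cc1 | intermediate
16 | 3,5-bis(benzyloxy)phenol | Oc1cc(OCc2ccccc2)cc(OCc2ccccc2)c1 | starting material
17 | 3,5-bis(benzyloxy)-2-bromophenol | Oc1cc(OCc2ccccc2)cc(OCc2ccccc2)c1Br | intermediate
18 | [3,5-bis(benzyloxy)-2-bromophenoxy]trimethylsilane | C[Si](C)(C)Oc1cc(OCc2ccccc2)cc(OCc2ccccc2)c1Br | intermediate (not isolated)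
19 | lithium 3,5-bis(benzyloxy)-2-(trimethylsilyl)phenolate | [Li+].[O-]c1cc(OCc2ccccc2)cc(OCc2ccccc2)c1[Si](C)(C)C | intermediate (not isolated)
20 | 3,5-bis(benzyloxy)-2-(trimethylsilyl)phenyl trifluoromethanesulfonate | C[Si](C)(C)c1c(OS(=O)(=O)C(F)(F)F)cc(OCc2ccccc2)cc1OCc1ccccc1 | intermediate
21 | potassium alkoxide of hydroxy amide 14, (2S,3R) | [K+].CON(C)C(=O)[C@@H](c1cc(-c2cc(=O)c3c(OCc4ccccc4)cc(OCc4ccccc4)cc3o2)ccc1OCc1ccccc1)[C@@H]([O-])c1ccc(OCc2ccccc2)cc1 | intermediate (not isolated)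
22 | 3,5-bis(benzyloxy)benzyne (1,2-didehydro-3,5-bis(benzyloxy)benzene) | C1#CC(OCc2ccccc2)=CC(OCc2ccccc2)=C1 | intermediate (not isolated)
23 | aryl potassium from O-arylation: (2S,3R)-3-[3,5-bis(benzyloxy)-2-potassiophenoxy] derivative of the Weinreb amide | [K+].CON(C)C(=O)[C@@H](c1cc(-c2cc(=O)c3c(OCc4ccccc4)cc(OCc4ccccc4)cc3o2)ccc1OCc1ccccc1)[C@@H](Oc1cc(OCc2ccccc2)cc(OCc2ccccc2)[c-]1)c1ccc(OCc2ccccc2)cc1 | intermediate (not isolated)
24 | potassium (2R,3S)-3-{2-(benzyloxy)-5-[5,7-bis(benzyloxy)-4-oxo-4H-chromen-2-yl]phenyl}-5,7-bis(benzyloxy)-2-[4-(benzyloxy)phenyl]-4-[methoxy(methyl)amino]chroman-4-olate (C4 configuration open) | [K+].[O-]C1(N(C)OC)c2c(OCc3ccccc3)cc(OCc3ccccc3)cc2O[C@@H](c2ccc(OCc3ccccc3)cc2)[C@@H]1c1cc(-c2cc(=O)c3c(OCc4ccccc4)cc(OCc4ccccc4)cc3o2)ccc1OCc1ccccc1 | intermediate (not isolated)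
25 | (2R,3S)-3-{2-(benzyloxy)-5-[5,7-bis(benzyloxy)-4-oxo-4H-chromen-2-yl]phenyl}-5,7-bis(benzyloxy)-2-[4-(benzyloxy)phenyl]chroman-4-one | O=C1c2c(OCc3ccccc3)cc(OCc3ccccc3)cc2O[C@@H](c2ccc(OCc3ccccc3)cc2)[C@@H]1c1cc(-c2cc(=O)c3c(OCc4ccccc4)cc(OCc4ccccc4)cc3o2)ccc1OCc1ccccc1 | intermediate
26 | (2R,3S)-5,7-dihydroxy-3-[2-hydroxy-5-(5,7-dihydroxy-4-oxo-4H-chromen-2-yl)phenyl]-2-(4-hydroxyphenyl)chroman-4-one | O=C1c2c(O)cc(O)cc2O[C@@H](c2ccc(O)cc2)[C@@H]1c1cc(-c2cc(=O)c3c(O)cc(O)cc3o2)ccc1O | target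

Total step count: 12. Longest linear sequence: 10 (steps 1 to 8, 11, 12).

**Steps most likely to fail**

1. Step 11 (proposed new method). The unmasked alkoxide may undergo retro-aldol cleavage or β-elimination before it meets the aryne, or the aryl carbanion may be protonated before it acylates. Either would erode enantiopurity or prevent ring closure. The fallback forms the two bonds in separate, known operations (Mitsunobu etherification with inversion, then Friedel–Crafts acylation). It sets out from acid 7, which is coupled (PivCl, Et3N, LiCl) with (S)-4-benzyl-1,3-oxazolidin-2-one to give the enantiomeric-auxiliary imide F1. Boron-mediated syn-aldol (Bu2BOTf, i-Pr2NEt, then 11) should give the (2S,3S) syn adduct F2. Methanolysis with MeMgBr/MeOH gives methyl ester F3. Mitsunobu reaction with phenol 16 (DIAD, PPh3) should invert the carbinol centre to give the (2S,3R) aryl ether F4. Me3SnOH cleaves the ester under neutral conditions to acid F5. TFAA in CH2Cl2 at 0 °C then closes the same C4–C4a bond by intramolecular Friedel–Crafts acylation of the very electron-rich aryl ether. The fallback comes back to the route at 25.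

2. Step 6. Retro-aldol equilibration or α-epimerisation under the amine/magnesium conditions may lower the diastereomer ratio, or the facial sense may not carry over to the arylacetyl imide. The fallback replaces kinetic anti control by syn control plus thermodynamic correction. It sets out from 10: boron-mediated syn-aldol (Bu2BOTf, i-Pr2NEt, then 11, oxidative work-up) should give the (2R,3R) syn adduct F6, which has the required carbinol configuration. The operations of steps 7, 8 and 11 then lead through the syn Weinreb amide F7 and its triethylsilyl ether F8 to the cis-chromanone F9. C3 of F9 lies between the ketone and an aryl ring and should be epimerised (catalytic DBU, CH2Cl2) to the diequatorial trans isomer. The fallback comes back to the route at 25.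

3. Step 12. Over-reduction may occur (saturation of the flavone C2=C3 bond, hydrogenolysis of the benzylic C2–O1 bond of the flavanone), or cleavage of the six ethers may stop short. The fallback is a non-reductive Lewis-acid debenzylation of 25 with BCl3 and pentamethylbenzene as benzyl-cation trap (CH2Cl2, −78 °C). It sets out from 25 and arrives directly at 26 without any new compound.

**Further compounds**

F1 | step 11 | (S)-4-benzyl-3-(2-{2-(benzyloxy)-5-[5,7-bis(benzyloxy)-4-oxo-4H-chromen-2-yl]phenyl}acetyl)-1,3-oxazolidin-2-one | O=C(Cc1cc(-c2cc(=O)c3c(OCc4ccccc4)cc(OCc4ccccc4)cc3o2)ccc1OCc1ccccc1)N1[C@@H](Cc2ccccc2)COC1=O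
F2 | step 11 | (S)-4-benzyl-3-[(2S,3S)-2-(ArF)-3-[4-(benzyloxy)phenyl]-3-hydroxypropanoyl]-1,3-oxazolidin-2-one (syn) | O=C([C@@H](c1cc(-c2cc(=O)c3c(OCc4ccccc4)cc(OCc4ccccc4)cc3o2)ccc1OCc1ccccc1)[C@H](O)c1ccc(OCc2ccccc2)cc1)N1[C@@H](Cc2ccccc2)COC1=O
F3 | step 11 | methyl (2S,3S)-2-(ArF)-3-[4-(benzyloxy)phenyl]-3-hydroxypropanoate | COC(=O)[C@@H](c1cc(-c2cc(=O)c3c(OCc4ccccc4)cc(OCc4ccccc4)cc3o2)ccc1OCc1ccccc1)[C@H](O)c1ccc(OCc2ccccc2)cc1
F4 | step 11 | methyl (2S,3R)-2-(ArF)-3-[3,5-bis(benzyloxy)phenoxy]-3-[4-(benzyloxy)phenyl]propanoate | COC(=O)[C@@H](c1cc(-c2cc(=O)c3c(OCc4ccccc4)cc(OCc4ccccc4)cc3o2)ccc1OCc1ccccc1)[C@@H](Oc1cc(OCc2ccccc2)cc(OCc2ccccc2)c1)c1ccc(OCc2ccccc2)cc1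
F5 | step 11 | (2S,3R)-2-(ArF)-3-[3,5-bis(benzyloxy)phenoxy]-3-[4-(benzyloxy)phenyl]propanoic acid | OC(=O)[C@@H](c1cc(-c2cc(=O)c3c(OCc4ccccc4)cc(OCc4ccccc4)cc3o2)ccc1OCc1ccccc1)[C@@H](Oc1cc(OCc2ccccc2)cc(OCc2ccccc2)c1)c1ccc(OCc2ccccc2)cc1
F6 | step 6 | (R)-4-benzyl-3-[(2R,3R)-2-(ArF)-3-[4-(benzyloxy)phenyl]-3-hydroxypropanoyl]-1,3-oxazolidin-2-one (syn) | O=C([C@H](c1cc(-c2cc(=O)c3c(OCc4ccccc4)cc(OCc4ccccc4)cc3o2)ccc1OCc1ccccc1)[C@@H](O)c1ccc(OCc2ccccc2)cc1)N1[C@H](Cc2ccccc2)COC1=O
F7 | step 6 | (2R,3R)-2-(ArF)-3-[4-(benzyloxy)phenyl]-3-hydroxy-N-methoxy-N-methylpropanamide | CON(C)C(=O)[C@H](c1cc(-c2cc(=O)c3c(OCc4ccccc4)cc(OCc4ccccc4)cc3o2)ccc1OCc1ccccc1)[C@@H](O)c1ccc(OCc2ccccc2)cc1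
F8 | step 6 | (2R,3R)-2-(ArF)-3-[4-(benzyloxy)phenyl]-N-methoxy-N-methyl-3-(triethylsilyloxy)propanamide | CON(C)C(=O)[C@H](c1cc(-c2cc(=O)c3c(OCc4ccccc4)cc(OCc4ccccc4)cc3o2)ccc1OCc1ccccc1)[C@@H](O[Si](CC)(CC)CC)c1ccc(OCc2ccccc2)cc1
F9 | step 6 | (2R,3R)-3-(ArF)-5,7-bis(benzyloxy)-2-[4-(benzyloxy)phenyl]chroman-4-one (2,3-cis) | O=C1c2c(OCc3ccccc3)cc(OCc3ccccc3)cc2O[C@@H](c2ccc(OCc3ccccc3)cc2)[C@H]1c1cc(-c2cc(=O)c3c(OCc4ccccc4)cc(OCc4ccccc4)cc3o2)ccc1OCc1ccccc1
F0 | step 12 | none | none
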